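The product, free or held in the idle adduct, comes from one catalysed step, so its amount at the end is that step's rate summed over the run.

    gas phase ⇌ dissolved gas, rate k1*(csat - [dissolved gas]) (k1 = 0.39 s⁻¹, csat = 1.2 mM)
    substrate + dissolved gas + free catalyst → free catalyst + product (k2 = 28000 M⁻² s⁻¹)
    free catalyst + impurity → spent catalyst (k3 = 1700 M⁻¹ s⁻¹)
    dissolved gas + product ⇌ idle adduct, settled at all times (K4 = 920 M⁻¹)

substrate 20 mM; gas phase 1.2 mM (held); free catalyst 40 µM; impurity 17 µM; time 2.0 min

- what is said of product includes idle adduct
- at the start none of the gas is dissolved
- run time (flask): 2.0 min

* the product and idle adduct together standing at 2.0 min, as a percentage of the substrate charged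
* the change that raises the amount of product and idle adduct together at 2.0 min, in percent of the substrate charged most ("none" if none brings more than 2 percentage points) (delta / eta / gamma / none)
* amount of product and idle adduct together at 2.0 min, in percent of the substrate charged, after delta

- delta: doubling the amount of free catalyst, all else as stated
- eta: doubling the transfer coefficient of step 1, all else as stated
- gamma: doubling the saturation concentration of gas phase, all else as stated

By hand, with dissolved gas taken at saturation and the catalyst as charged, each substrate molecule turns over with a pseudo-first-order constant of 0.0806 min⁻¹, which comes to 16.1% over 2.0 min. Catalyst loss, gas supply and substrate use slow this rate.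

The impurity takes free catalyst one for one, leaving 23.0 µM. The impurity falls with a time constant of about 0.426 min, shorter than the run, but the catalyst works until it is lost. So the quantity to carry is the mean working catalyst, 25.7 µM: the time-average of free catalyst over the run, namely the survivors plus the logarithm of charge over survivors, divided by the impurity constant and the time. This gives a factor of 0.643.

Dissolved gas stands where transfer balances consumption. The transfer coefficient 0.39 s⁻¹ exceeds the consumption constant 0.0129 s⁻¹, so the factor is 0.968.

Substrate also falls as it is used, so the product of the factors, 0.100, enters as an exponent and gives 9.55%. The same reckoning gives 21.1% for delta, 18.2% for gamma and 9.70% for eta, so delta leads.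

The forecast gives 9%, chooses delta and puts that change at 20%, holding that "Gas transfer is much faster than its consumption". Its two figures stand a little below this reckoning's.

The flask gives 9.10%, and delta, ahead with a gain of 11 percentage points, gives 20.2%. By 1.00 min the conversion in this flask has 54% of its turnover up to 2.0 min behind it; the mean working catalyst reckoned to that time, 28.4 µM, puts that share at 55.3%. A neighbour charged with 0.16 mM of free catalyst has a mean working catalyst of 144 µM, which gives 38.1%, and that neighbour stands at 36.6%.

(The numbers of this flask were drawn at random within sensible limits; the run is a simulation.)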